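The side chain is cut at its C9'–C10' bond, where allylic CH2 C9' meets vinylic CH C10' of the third trisubstituted olefin counted from the ring. One operation, 9-BBN hydroboration followed by B-alkyl Suzuki–Miyaura coupling, joins a ring-bearing C12 fragment to a C9 (E)-alkenyl iodide and leaves all olefin geometries untouched. It exploits the terminal C8'=C9' vinyl group of a 1,3-diene, the only monosubstituted olefin present, as a latent homoallylic nucleophile. The precursor is a cis-hydroxy dioxolane of the cyclohexenone ring carrying a (2E,6E)-3,7-dimethylnona-2,6,8-trienyl chain; its C4 and C5 stereocentres come from one Noyori hydrogenation with dynamic kinetic resolution.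

Key step: step 10

Remark: the antipode of the ruthenium catalyst in step 7 is chosen to give the 8S series; the sense must be confirmed on the first run.

Ring positions C8 and C9 of the spiroketal intermediates become C4 and C5 of the target cyclohexenone.

Step 1
Reactants: 1 1,4-dioxaspiro[4.5]dec-6-en-8-one
Product: 2 7-iodo-1,4-dioxaspiro[4.5]dec-6-en-8-one
Conditions: I2, pyridine/CH2Cl2 (1:1), 0 °C to rt
Reagents that add atoms: iodine [I][I]
Why: α-Iodination of the enone by pyridine addition, iodination of the resulting enolate and E1cB loss of pyridine should place iodine only on the α-carbon C7 and leave the base-stable dioxolane untouched.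

Step 2
Reactants: 2 7-iodo-1,4-dioxaspiro[4.5]dec-6-en-8-one
Product: 3 7-methyl-1,4-dioxaspiro[4.5]dec-6-en-8-one
Conditions: MeB(OH)2 (2 equiv), PdCl2(dppf) (5 mol %), K2CO3 (3 equiv), 1,4-dioxane/H2O, 90 °C
Reagents that add atoms: methylboronic acid CB(O)O
Why: Suzuki–Miyaura methylation of the α-iodoenone should replace iodine by CH3 at the sp2 carbon under basic conditions that the ketal tolerates.

Step 3
Reactants: 4 geranyl acetate, (2E)-3,7-dimethylocta-2,6-dien-1-yl acetate
Product: 5 (2E,6E)-3,7-dimethyl-8-oxoocta-2,6-dien-1-yl acetate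
Conditions: SeO2 (1.2 equiv), 95% EtOH, reflux
Reagents that add atoms: selenium dioxide O=[Se]=O
Why: Riley allylic oxidation (ene reaction then [2,3]-sigmatropic shift) should attack the (E)-methyl group of the electron-richer terminal olefin and, with stoichiometric SeO2 at reflux, carry it on to the (E)-enal, the olefin next to the acetate being deactivated.

Step 4
Reactants: 5 (2E,6E)-3,7-dimethyl-8-oxoocta-2,6-dien-1-yl acetate
Product: 7 (2E,6E)-3,7-dimethylnona-2,6,8-trien-1-ol, via trienyl acetate 6 (not isolated)
Conditions: Ph3PCH3Br (1.15 equiv), KOt-Bu (1.1 equiv), THF, −78 to 0 °C; then MeOH, K2CO3 (cat.), rt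
Reagents that add atoms: methyltriphenylphosphonium bromide C[P+](c1ccccc1)(c1ccccc1)c1ccccc1.[Br-]
Why: Wittig methylenation should turn the enal into the terminal 1,3-diene without touching either trisubstituted (E)-olefin, and Zemplén-type methanolysis in the same flask frees the allylic alcohol.

Step 5
Reactants: 7 (2E,6E)-3,7-dimethylnona-2,6,8-trien-1-ol
Product: 8 (2E,6E)-1-bromo-3,7-dimethylnona-2,6,8-triene
Conditions: CBr4, PPh3, CH2Cl2, 0 °C
Reagents that add atoms: carbon tetrabromide BrC(Br)(Br)Br
Why: Appel bromination substitutes the primary allylic hydroxyl by SN2 under neutral conditions, so neither allylic transposition nor addition to the diene is expected.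

Step 6
Reactants: 3 7-methyl-1,4-dioxaspiro[4.5]dec-6-en-8-one; 8 (2E,6E)-1-bromo-3,7-dimethylnona-2,6,8-triene
Product: 10 rac-9-[(2E,6E)-3,7-dimethylnona-2,6,8-trien-1-yl]-7-methyl-1,4-dioxaspiro[4.5]dec-6-en-8-one, via lithium dienolate 9 (not isolated)
Conditions: LDA (1.05 equiv), THF, −78 °C; then 8, DMPU, −78 to −20 °C
Reagents that add atoms: none
Why: Kinetic deprotonation can occur only at C9 (spiro carbon C5 carries no γ-proton), and SN2 alkylation of the cross-conjugated lithium dienolate by the allylic bromide should give the C9-allylated enone, racemic on purpose because step 7 corrects C9.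

Step 7
Reactants: 10 rac-9-[(2E,6E)-3,7-dimethylnona-2,6,8-trien-1-yl]-7-methyl-1,4-dioxaspiro[4.5]dec-6-en-8-one
Product: 11 (8S,9S)-9-[(2E,6E)-3,7-dimethylnona-2,6,8-trien-1-yl]-7-methyl-1,4-dioxaspiro[4.5]dec-6-en-8-ol
Conditions: H2 (8 atm), RuCl2(tolbinap)(dpen) (0.5 mol %; the unlike diphosphine/diamine diastereomer, as the single enantiomer that gives 11), KOt-Bu (20 mol %), i-PrOH, 25 °C
Reagents that add atoms: none
Why: Noyori asymmetric hydrogenation with dynamic kinetic resolution: alkoxide equilibrates the C9 epimers through the dienolate, the outer-sphere RuH/NH catalyst reduces only C=O (diene and trisubstituted olefins stay), the catalyst sets C8 as S, and the cis preference known for 2-substituted cyclohexanones should funnel the material into the (8S,9S) isomer.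

Step 8
Reactants: 12 5-bromo-2-methylpent-2-ene
Product: 13 6-methylhept-5-en-1-yne
Conditions: lithium acetylide–ethylenediamine complex (1.3 equiv), DMSO, 10 °C to rt
Reagents that add atoms: lithium acetylide ethylenediamine complex [Li+].[C-]#C.NCCN
Why: SN2 alkylation of lithium acetylide by the primary homoallylic bromide in DMSO should give the terminal alkyne.

Step 9
Reactants: 13 6-methylhept-5-en-1-yne
Product: 15 (E)-1-iodo-2,6-dimethylhepta-1,5-diene, via alkenyldimethylalane 14 (not isolated)
Conditions: AlMe3 (2 equiv), Cp2ZrCl2 (25 mol %), CH2Cl2, 0 °C to rt; then I2, THF, −30 to 0 °C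
Reagents that add atoms: trimethylaluminium C[Al](C)C; iodine [I][I]
Why: Negishi zirconium-catalysed methylalumination adds CH3 and Al syn across the alkyne with Al on the terminal carbon, and iodinolysis of the C–Al bond with retention should give the (E)-iodide.

Step 10
Reactants: 11 (8S,9S)-9-[(2E,6E)-3,7-dimethylnona-2,6,8-trien-1-yl]-7-methyl-1,4-dioxaspiro[4.5]dec-6-en-8-ol; 15 (E)-1-iodo-2,6-dimethylhepta-1,5-diene
Product: 17 (8S,9S)-7-methyl-9-[(2E,6E,10E)-3,7,11,15-tetramethylhexadeca-2,6,10,14-tetraen-1-yl]-1,4-dioxaspiro[4.5]dec-6-en-8-ol, via bis(9-BBN) adduct 16 (not isolated)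
Conditions: 9-BBN (2.3 equiv), THF, 0 °C to rt; then 15 (1.2 equiv), PdCl2(dppf) (5 mol %), AsPh3 (10 mol %), Cs2CO3 (3 equiv), DMF/H2O, rt
Reagents that add atoms: none
Why: 9-BBN adds B–H syn across the terminal C8'=C9' double bond of the diene with boron on the CH2 terminus (a second equivalent is consumed by the ring C8 hydroxyl as a borinate) to give homoallylic borane 16, whose base-activated borate transfers the primary alkyl group to the alkenylpalladium iodide formed by oxidative addition of 15 to zerovalent palladium, and reductive elimination makes the C9'–C10' sp3–sp2 bond. The closest known reaction type is the B-alkyl Suzuki–Miyaura coupling of a 9-BBN hydroboration product with an (E)-alkenyl iodide. No ring is closed and no stereocentre is created; the ring stereocentres C8 and C9 are remote from the reacting atoms and are not touched. The step needs site selectivity in the hydroboration, secured because the vinyl group is the only monosubstituted olefin and bulky 9-BBN ignores the three trisubstituted olefins and the dioxolane-masked carbonyl at room temperature. It also needs retention of both olefin geometries, secured because oxidative addition and reductive elimination are stereoretentive at C10' and the C6'=C7' olefin never takes part. β-Hydride elimination from the alkylpalladium intermediate is held back by the wide-bite-angle dppf ligand, which speeds reductive elimination.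

Step 11
Reactants: 17 (8S,9S)-7-methyl-9-[(2E,6E,10E)-3,7,11,15-tetramethylhexadeca-2,6,10,14-tetraen-1-yl]-1,4-dioxaspiro[4.5]dec-6-en-8-ol
Product: 18 (4S,5S)-4-hydroxy-3-methyl-5-[(2E,6E,10E)-3,7,11,15-tetramethylhexadeca-2,6,10,14-tetraen-1-yl]cyclohex-2-en-1-one
Conditions: PPTS (20 mol %), acetone/H2O (10:1), 50 °C
Reagents that add atoms: water O
Why: Acid-catalysed hydrolysis of the allylic dioxolane through its allyl-stabilised oxocarbenium ion should release the conjugated enone; C4 and C5 are not α to the carbonyl and cannot epimerise, and the mild acid avoids dehydration to a phenol.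

Compound list
1 | 1,4-dioxaspiro[4.5]dec-6-en-8-one | O=C1C=CC2(CC1)OCCO2 | starting material
2 | 7-iodo-1,4-dioxaspiro[4.5]dec-6-en-8-one | O=C1C(I)=CC2(CC1)OCCO2 | intermediate
3 | 7-methyl-1,4-dioxaspiro[4.5]dec-6-en-8-one | CC1=CC2(CCC1=O)OCCO2 | intermediate
4 | geranyl acetate, (2E)-3,7-dimethylocta-2,6-dien-1-yl acetate | CC(C)=CCC/C(C)=C/COC(C)=O | starting material
5 | (2E,6E)-3,7-dimethyl-8-oxoocta-2,6-dien-1-yl acetate | O=C/C(C)=C/CC/C(C)=C/COC(C)=O | intermediate
6 | (2E,6E)-3,7-dimethylnona-2,6,8-trien-1-yl acetate (formed in the flask in step 4) | C=C/C(C)=C/CC/C(C)=C/COC(C)=O | intermediate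
7 | (2E,6E)-3,7-dimethylnona-2,6,8-trien-1-ol | C=C/C(C)=C/CC/C(C)=C/CO | intermediate
8 | (2E,6E)-1-bromo-3,7-dimethylnona-2,6,8-triene | C=C/C(C)=C/CC/C(C)=C/CBr | intermediate
9 | lithium 7-methyl-1,4-dioxaspiro[4.5]deca-6,8-dien-8-olate (formed in the flask in step 6) | [Li+].[O-]C1=CCC2(OCCO2)C=C1C | intermediate
10 | rac-9-[(2E,6E)-3,7-dimethylnona-2,6,8-trien-1-yl]-7-methyl-1,4-dioxaspiro[4.5]dec-6-en-8-one | C=C/C(C)=C/CC/C(C)=C/CC1CC2(OCCO2)C=C(C)C1=O | intermediate
11 | (8S,9S)-9-[(2E,6E)-3,7-dimethylnona-2,6,8-trien-1-yl]-7-methyl-1,4-dioxaspiro[4.5]dec-6-en-8-ol | C=C/C(C)=C/CC/C(C)=C/C[C@H]1CC2(OCCO2)C=C(C)[C@H]1O | intermediate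
12 | 5-bromo-2-methylpent-2-ene | CC(C)=CCCBr | starting material
13 | 6-methylhept-5-en-1-yne | CC(C)=CCCC#C | intermediate
14 | (E)-(2,6-dimethylhepta-1,5-dien-1-yl)dimethylalane (formed in the flask in step 9) | CC(C)=CCC/C(C)=C/[Al](C)C | intermediate
15 | (E)-1-iodo-2,6-dimethylhepta-1,5-diene | CC(C)=CCC/C(C)=C/I | intermediate
16 | (8S,9S)-8-[(9-borabicyclo[3.3.1]nonan-9-yl)oxy]-9-[(2E,6E)-9-(9-borabicyclo[3.3.1]nonan-9-yl)-3,7-dimethylnona-2,6-dien-1-yl]-7-methyl-1,4-dioxaspiro[4.5]dec-6-ene (formed in the flask in step 10) | B3(C4CCCC3CCC4)CC/C(C)=C/CC/C(C)=C/C[C@H]1CC2(OCCO2)C=C(C)[C@H]1OB5C6CCCC5CCC6 | intermediate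
17 | (8S,9S)-7-methyl-9-[(2E,6E,10E)-3,7,11,15-tetramethylhexadeca-2,6,10,14-tetraen-1-yl]-1,4-dioxaspiro[4.5]dec-6-en-8-ol | CC(C)=CCC/C(C)=C/CC/C(C)=C/CC/C(C)=C/C[C@H]1CC2(OCCO2)C=C(C)[C@H]1O | intermediate
18 | (4S,5S)-4-hydroxy-3-methyl-5-[(2E,6E,10E)-3,7,11,15-tetramethylhexadeca-2,6,10,14-tetraen-1-yl]cyclohex-2-en-1-one | CC(C)=CCC/C(C)=C/CC/C(C)=C/CC/C(C)=C/C[C@H]1CC(=O)C=C(C)[C@H]1O | target

Total step count: 11.
Longest linear sequence: 7 steps (steps 3, 4, 5, 6, 7, 10, 11, from geranyl acetate).

Steps most likely to fail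

Step 7. Epimerisation at C9 may be too slow compared with reduction, so that the dynamic kinetic resolution collapses into a simple kinetic resolution, or the catalyst may discriminate the carbonyl faces poorly. The fallback sets out from 10. Reduction with LiBH(s-Bu)3 (THF, −78 °C; 1,2-addition from the face opposite the C9 chain, as with other α-methyl enones) should give the cis alcohol as a racemate, that is 11 together with its enantiomer (8R,9R)-9-[(2E,6E)-3,7-dimethylnona-2,6,8-trien-1-yl]-7-methyl-1,4-dioxaspiro[4.5]dec-6-en-8-ol F1. Lipase-catalysed transesterification (Candida antarctica lipase B, vinyl acetate, MTBE, 30 °C) is expected, by the empirical size rule for lipases with the C9 branch as the large group, to acetylate the 8S alcohol to (8S,9S)-9-[(2E,6E)-3,7-dimethylnona-2,6,8-trien-1-yl]-7-methyl-1,4-dioxaspiro[4.5]dec-6-en-8-yl acetate F2 and to leave F1. After chromatographic separation, methanolysis of F2 (K2CO3, MeOH) comes back to the route at 11.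

Step 10. Transmetallation of the O-borylated alkylborane may be sluggish, so that β-hydride elimination and protodeboronation compete with the cross-coupling. The fallback sets out from 11 and passes through the same borane 16. Oxidative work-up (NaOH, H2O2) gives the diol (8S,9S)-9-[(2E,6E)-9-hydroxy-3,7-dimethylnona-2,6-dien-1-yl]-7-methyl-1,4-dioxaspiro[4.5]dec-6-en-8-ol F3. Selective iodination of the primary hydroxyl (I2, PPh3, imidazole, CH2Cl2, 0 °C) gives the iodide (8S,9S)-9-[(2E,6E)-9-iodo-3,7-dimethylnona-2,6-dien-1-yl]-7-methyl-1,4-dioxaspiro[4.5]dec-6-en-8-ol F4. Nickel-catalysed reductive cross-electrophile coupling of F4 with 15 (NiBr2(dme), 2,2'-bipyridine, Mn powder, NaI, DMPU, rt) forms the same C9'–C10' bond by an alkyl-radical pathway that tolerates the free hydroxyl, and comes back to the route at 17.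

Step 6. Proton transfer between product and dienolate may lead to dialkylation, and the dienyl allylic bromide may decompose before it is consumed. The fallback sets out from 3 and from trienyl acetate 6, which is isolated after the Wittig stage of step 4 so that methanolysis and step 5 are skipped. The lithium dienolate 9 (LDA, THF, −78 °C) is allylated by 6 under palladium catalysis (Pd2(dba)3, dppf, LiCl, THF, 0 °C to rt; Tsuji–Trost reaction). Attack at the unsubstituted terminus of the π-allyl complex with retention of the E geometry should give 10, where the route is rejoined; no new compound arises.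

Further compounds
F1 | step 7 | (8R,9R)-9-[(2E,6E)-3,7-dimethylnona-2,6,8-trien-1-yl]-7-methyl-1,4-dioxaspiro[4.5]dec-6-en-8-ol | C=C/C(C)=C/CC/C(C)=C/C[C@@H]1CC2(OCCO2)C=C(C)[C@@H]1O
F2 | step 7 | (8S,9S)-9-[(2E,6E)-3,7-dimethylnona-2,6,8-trien-1-yl]-7-methyl-1,4-dioxaspiro[4.5]dec-6-en-8-yl acetate | C=C/C(C)=C/CC/C(C)=C/C[C@H]1CC2(OCCO2)C=C(C)[C@H]1OC(C)=O
F3 | step 10 | (8S,9S)-9-[(2E,6E)-9-hydroxy-3,7-dimethylnona-2,6-dien-1-yl]-7-methyl-1,4-dioxaspiro[4.5]dec-6-en-8-ol | OCC/C(C)=C/CC/C(C)=C/C[C@H]1CC2(OCCO2)C=C(C)[C@H]1O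
F4 | step 10 | (8S,9S)-9-[(2E,6E)-9-iodo-3,7-dimethylnona-2,6-dien-1-yl]-7-methyl-1,4-dioxaspiro[4.5]dec-6-en-8-ol | ICC/C(C)=C/CC/C(C)=C/C[C@H]1CC2(OCCO2)C=C(C)[C@H]1O
F0 | step 6 | none | none
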